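**Plan**

1. Both ketones are taken back to secondary alcohols and the enone C=C to an alkyne. The E-trisubstituted C=C between the benzylic CH2 of the benzene ring and the CH2 alpha to the side-chain ketone, with its methyl on the alkene carbon nearer that ketone, is then cut at two bonds (vinyl C–CH3 and vinyl CH–CH2Ar); this 2-methylalk-1-enyl unit is what a terminal alkyne gives on syn methylmetalation, which makes the key step possible.
2. Further cuts: the bond between the propargylic CH2 and the future side-chain ketone carbon (propargylation of an aldehyde), and the bond between the ring-acyl carbon and the alkyne (acetylide addition to a ring-bound formyl group). Reconnecting the formyl and carboxyl carbons leads to a meso cis-fused bicyclo[3.3.0]octanone from a Weiss–Cook condensation.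
3. Forward: both five-membered carbocycles form together in step 1. One is reduced to CH2 groups and becomes the cyclopentane of the target; the other is opened by ozonolysis of its enol silane. The enone arm, the three-carbon alkyne arm and finally the arene are joined in that order; the only later ring is a transient lactone/lactol that differentiates the two arms.
4. Stereochemistry: the cis relation of the two methyl-bearing quaternary carbons comes from the cis ring fusion, and their absolute configuration from deprotonation of the meso ketone by a chiral lithium amide. The alkene geometries come from syn carbometalation with retentive coupling and from trans hydroalumination of the propargylic alcohol; the carbinol centres are left uncontrolled because both end as ketones.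

Key step: step 15

Assumption 1: step 5 is written for the lithium amide enantiomer that removes the methylene proton leading to enol silane 10.
Assumption 2: the carbinol carbons created in steps 7 and 9 are formed and carried as epimer mixtures and are drawn without configuration, since step 18 converts both into carbonyl carbons.

**Route**

Step 1
Reactants: 1 butane-2,3-dione; 2 dimethyl 3-oxopentanedioate (2 equiv)
Product: 3 tetramethyl cis-1,5-dimethyl-3,7-dioxobicyclo[3.3.0]octane-2,4,6,8-tetracarboxylate
Conditions: aq. NaHCO3 (pH 8.3), rt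
Reagents that add atoms: none
Why: Weiss–Cook condensation, in which two aldol/Michael sequences of the 1,2-diketone with two equivalents of the 3-oxoglutarate build both five-membered rings at once; a bicyclo[3.3.0]octane can only be cis-fused, so the two methyl-bearing quaternary carbons are set cis.

Step 2
Reactants: 3 tetramethyl cis-1,5-dimethyl-3,7-dioxobicyclo[3.3.0]octane-2,4,6,8-tetracarboxylate
Product: 4 cis-1,5-dimethylbicyclo[3.3.0]octane-3,7-dione
Conditions: 1 M HCl, AcOH, reflux
Reagents that add atoms: none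
Why: Acid hydrolysis and fourfold decarboxylation of the beta-keto esters should leave the meso diketone, whose quaternary ring-fusion carbons cannot epimerise.

Step 3
Reactants: 4 cis-1,5-dimethylbicyclo[3.3.0]octane-3,7-dione
Product: 5 mono-ketal of 4 with 2,2-dimethylpropane-1,3-diol
Conditions: 2,2-dimethylpropane-1,3-diol (1 equiv), TsOH·H2O (cat.), toluene, reflux, Dean–Stark
Reagents that add atoms: 2,2-dimethylpropane-1,3-diol, OCC(C)(C)CO
Why: Acid-catalysed ketalisation with one equivalent of diol is statistical, so the mono-ketal is separated and bis-ketal and diketone are recycled; the product keeps the mirror plane.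

Step 4
Reactants: 5 mono-ketal of 4 with 2,2-dimethylpropane-1,3-diol
Product: 8 cis-1,5-dimethylbicyclo[3.3.0]octan-3-one, via hydrazone 6 (not isolated), via deoxygenated ketal 7 (not isolated)
Conditions: N2H4·H2O, KOH, diethylene glycol, 130 then 200 °C; then 2 M HCl, acetone, rt
Reagents that add atoms: none
Why: Wolff–Kishner reduction (Huang-Minlon procedure) removes the free carbonyl under basic conditions that the ketal tolerates, and aqueous acid then releases the remaining ketone as a meso compound.

Step 5
Reactants: 8 cis-1,5-dimethylbicyclo[3.3.0]octan-3-one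
Product: 10 (1S,5R)-1,5-dimethyl-3-(trimethylsilyloxy)bicyclo[3.3.0]oct-2-ene, via lithium enolate 9 (not isolated)
Conditions: C2-symmetric bis(1-phenylethyl)amine (enantiomer chosen for the 1S,5R configuration of 10), n-BuLi, LiCl, THF, −78 °C; 8, −100 °C; then Me3SiCl, −100 °C to rt
Reagents that add atoms: chlorotrimethylsilane, C[Si](C)(C)Cl
Why: Enantioselective deprotonation of a meso ketone by a C2-symmetric chiral lithium amide (LiCl-assisted, known for cis-bicyclo[3.3.0]octan-3-ones) removes one of the two enantiotopic alpha-methylene protons and O-silylation fixes the enolate, so the reagent sets the absolute configuration of both quaternary carbons in one operation.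

Step 6
Reactants: 10 (1S,5R)-1,5-dimethyl-3-(trimethylsilyloxy)bicyclo[3.3.0]oct-2-ene
Product: 12 2-[(1R,2R)-2-formyl-1,2-dimethylcyclopentyl]acetic acid, via silyl ester 11 (not isolated)
Conditions: O3, CH2Cl2, −78 °C; Me2S, −78 °C to rt; aqueous work-up
Reagents that add atoms: ozone, [O-][O+]=O
Why: Ozonolysis of the silyl enol ether cleaves the enol C=C bond to a formyl group on one quaternary carbon and a silyl ester (hydrolysed on work-up) on the other arm, so the two termini emerge differentiated and at the oxidation levels needed next, with no epimerisable centre.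

Step 7
Reactants: 12 2-[(1R,2R)-2-formyl-1,2-dimethylcyclopentyl]acetic acid; 13 2-methylbut-3-yn-2-ol
Product: 16 (4aR,7aR)-1-(3-hydroxy-3-methylbut-1-yn-1-yl)-4a,7a-dimethylhexahydrocyclopenta[c]pyran-3(1H)-one (both C1 epimers), via dilithium alkynolate 14 (not isolated), via hydroxy acid 15 (not isolated)
Conditions: 13 (3 equiv), n-BuLi (6 equiv), THF, −78 to 0 °C; 12, −78 to 0 °C; 1 M HCl; then TsOH·H2O (cat.), CH2Cl2, rt
Reagents that add atoms: none
Why: 1,2-Addition of a lithium acetylide to a non-enolisable aldehyde (excess reagent covers the carboxylic acid proton) is followed by acid-promoted lactonisation of the delta-hydroxy acid, which the two quaternary ring carbons favour; the new carbinol centre is uncontrolled and is later oxidised.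

Step 8
Reactants: 16 (4aR,7aR)-1-(3-hydroxy-3-methylbut-1-yn-1-yl)-4a,7a-dimethylhexahydrocyclopenta[c]pyran-3(1H)-one
Product: 17 (4aR,7aR)-1-(3-hydroxy-3-methylbut-1-yn-1-yl)-4a,7a-dimethyloctahydrocyclopenta[c]pyran-3-ol
Conditions: i-Bu2AlH (2.5 equiv), CH2Cl2, −78 °C; aq. potassium sodium tartrate
Reagents that add atoms: none
Why: Partial reduction of a delta-lactone with i-Bu2AlH should stop at the lactol because the aluminium hemiacetal is stable at −78 °C; the alkyne is inert and the tertiary hydroxyl only consumes one equivalent of hydride.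

Step 9
Reactants: 17 (4aR,7aR)-1-(3-hydroxy-3-methylbut-1-yn-1-yl)-4a,7a-dimethyloctahydrocyclopenta[c]pyran-3-ol; 18 3-bromoprop-1-yne
Product: 20 1-[(1R,2R)-2-(2-hydroxypent-4-yn-1-yl)-1,2-dimethylcyclopentyl]-4-methylpent-2-yne-1,4-diol (carbinol epimers), via allenylzinc bromide 19 (not isolated)
Conditions: Zn, THF/sat. aq. NH4Cl, 0 °C to rt
Reagents that add atoms: none
Why: Zinc-mediated Barbier propargylation, in which the lactol equilibrates with the hydroxy aldehyde and allenylzinc bromide adds by SE2' to give the homopropargylic alcohol; the new carbinol configuration is irrelevant because this carbon becomes the side-chain ketone.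

Step 10
Reactants: 20 1-[(1R,2R)-2-(2-hydroxypent-4-yn-1-yl)-1,2-dimethylcyclopentyl]-4-methylpent-2-yne-1,4-diol
Product: 21 (1R,2R)-1,2-dimethyl-1-[4-methyl-1,4-bis(triethylsilyloxy)pent-2-yn-1-yl]-2-[2-(triethylsilyloxy)pent-4-yn-1-yl]cyclopentane
Conditions: Et3SiOTf (4 equiv), 2,6-lutidine, CH2Cl2, −78 to 0 °C
Reagents that add atoms: triethylsilyl trifluoromethanesulfonate, CC[Si](CC)(CC)OS(=O)(=O)C(F)(F)F
Why: Silylation with a silyl triflate and a hindered base caps the two secondary and the tertiary hydroxyl so that no O–H bond consumes Me3Al in step 15; triethylsilyl is chosen because mild acid later removes it without touching the aryl triisopropylsilyl ether.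

Step 11
Reactants: 22 4-methoxy-3-methylphenol
Product: 23 (4-methoxy-3-methylphenoxy)triisopropylsilane
Conditions: i-Pr3SiCl, imidazole, DMF, rt
Reagents that add atoms: chlorotriisopropylsilane, CC(C)[Si](Cl)(C(C)C)C(C)C
Why: Standard silylation of a phenol; the bulky triisopropylsilyl ether withstands organolithium, hydride and organoaluminium reagents and shields its own ortho positions from metalation.

Step 12
Reactants: 23 (4-methoxy-3-methylphenoxy)triisopropylsilane
Product: 25 2-methoxy-3-methyl-5-(triisopropylsilyloxy)benzaldehyde, via aryllithium 24 (not isolated)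
Conditions: n-BuLi, TMEDA, Et2O, 0 °C to rt; DMF, 0 °C; 1 M HCl
Reagents that add atoms: N,N-dimethylformamide, CN(C)C=O
Why: Directed ortho-metalation, in which the methoxy group directs lithiation to its only free ortho position (the other carries the methyl group and the positions next to the bulky silyloxy group are shielded), followed by formylation with DMF.

Step 13
Reactants: 25 2-methoxy-3-methyl-5-(triisopropylsilyloxy)benzaldehyde
Product: 26 [2-methoxy-3-methyl-5-(triisopropylsilyloxy)phenyl]methanol
Conditions: NaBH4, MeOH/THF, 0 °C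
Reagents that add atoms: none
Why: Borohydride reduction of an aryl aldehyde, which leaves the aryl silyl ether untouched.

Step 14
Reactants: 26 [2-methoxy-3-methyl-5-(triisopropylsilyloxy)phenyl]methanol
Product: 27 2-methoxy-3-methyl-5-(triisopropylsilyloxy)benzyl bromide
Conditions: CBr4, PPh3, CH2Cl2, 0 °C
Reagents that add atoms: carbon tetrabromide, BrC(Br)(Br)Br
Why: Appel bromination of a benzylic alcohol under neutral conditions; the reactive ortho-alkoxybenzyl bromide is used promptly in step 15.

Step 15
Reactants: 21 (1R,2R)-1,2-dimethyl-1-[4-methyl-1,4-bis(triethylsilyloxy)pent-2-yn-1-yl]-2-[2-(triethylsilyloxy)pent-4-yn-1-yl]cyclopentane; 27 2-methoxy-3-methyl-5-(triisopropylsilyloxy)benzyl bromide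
Product: 29 (1R,2R)-1,2-dimethyl-1-[4-methyl-1,4-bis(triethylsilyloxy)pent-2-yn-1-yl]-2-{(4E)-6-[2-methoxy-3-methyl-5-(triisopropylsilyloxy)phenyl]-4-methyl-2-(triethylsilyloxy)hex-4-en-1-yl}cyclopentane, via alkenylalane 28 (not isolated)
Conditions: Me3Al (3 equiv), Cp2ZrCl2 (0.3 equiv), ClCH2CH2Cl, rt; volatiles removed in vacuo; 27 (1.2 equiv), Pd(PPh3)4 (5 mol %), THF, rt
Reagents that add atoms: trimethylaluminium, C[Al](C)C
Why: Cp2ZrCl2 and Me3Al form a methylzirconocene–alane pair that adds methyl and metal syn across the terminal triple bond of 21 with methyl on the internal carbon, and exchange to aluminium leaves the (E)-2-methylalk-1-enylalane 28 (zirconium-catalysed carboalumination). Zerovalent palladium then inserts into the benzylic C–Br bond of 27, the alkenyl group passes from aluminium to palladium with retention and reductive elimination joins the vinyl and benzylic carbons; the closest known reaction type is the palladium-catalysed cross-coupling of alkenylalanes with benzylic halides. No ring is closed and no stereocentre is formed, the two new bonds being vinyl C–CH3 and vinyl CH–CH2Ar. The step needs regio- and syn-selective addition and a stereoretentive coupling, which together fix the E geometry and are inherent in the mechanism; it also needs the terminal alkyne to react in preference to the internal one, which the two branched silyloxy-bearing carbons flanking the internal triple bond secure. All hydroxyl groups are silylated so that no O–H bond consumes the alane, the neighbouring oxygen is still a silyl ether and not a ketone so the new double bond cannot move into conjugation, and excess Me3Al is pumped off before the coupling so that methyl transfer does not compete.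

Step 16
Reactants: 29 (1R,2R)-1,2-dimethyl-1-[4-methyl-1,4-bis(triethylsilyloxy)pent-2-yn-1-yl]-2-{(4E)-6-[2-methoxy-3-methyl-5-(triisopropylsilyloxy)phenyl]-4-methyl-2-(triethylsilyloxy)hex-4-en-1-yl}cyclopentane
Product: 30 1-[(1R,2R)-2-{(4E)-2-hydroxy-6-[2-methoxy-3-methyl-5-(triisopropylsilyloxy)phenyl]-4-methylhex-4-en-1-yl}-1,2-dimethylcyclopentyl]-4-methylpent-2-yne-1,4-diol
Conditions: camphorsulfonic acid (cat.), MeOH/CH2Cl2, 0 °C to rt
Reagents that add atoms: none
Why: Acid-catalysed methanolysis cleaves the three alkyl triethylsilyl ethers while the aryl triisopropylsilyl ether is stable to mild acid, and propargylic carbinols do not ionise under these conditions.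

Step 17
Reactants: 30 1-[(1R,2R)-2-{(4E)-2-hydroxy-6-[2-methoxy-3-methyl-5-(triisopropylsilyloxy)phenyl]-4-methylhex-4-en-1-yl}-1,2-dimethylcyclopentyl]-4-methylpent-2-yne-1,4-diol
Product: 31 (2E)-1-[(1R,2R)-2-{(4E)-2-hydroxy-6-[2-methoxy-3-methyl-5-(triisopropylsilyloxy)phenyl]-4-methylhex-4-en-1-yl}-1,2-dimethylcyclopentyl]-4-methylpent-2-ene-1,4-diol
Conditions: NaAlH2(OCH2CH2OMe)2, THF, 0 °C to rt; aq. potassium sodium tartrate
Reagents that add atoms: none
Why: Alkoxide-directed trans-hydroalumination of a propargylic alcohol (here flanked by alkoxides on both sides) followed by protonolysis gives the E alkene, and the isolated trisubstituted alkene is not a substrate for the hydride.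

Step 18
Reactants: 31 (2E)-1-[(1R,2R)-2-{(4E)-2-hydroxy-6-[2-methoxy-3-methyl-5-(triisopropylsilyloxy)phenyl]-4-methylhex-4-en-1-yl}-1,2-dimethylcyclopentyl]-4-methylpent-2-ene-1,4-diol
Product: 32 (2E)-4-hydroxy-1-[(1R,2R)-2-{(4E)-6-[2-methoxy-3-methyl-5-(triisopropylsilyloxy)phenyl]-4-methyl-2-oxohex-4-en-1-yl}-1,2-dimethylcyclopentyl]-4-methylpent-2-en-1-one
Conditions: Dess–Martin periodinane, NaHCO3, CH2Cl2, 0 °C to rt
Reagents that add atoms: none
Why: Dess–Martin oxidation under bicarbonate buffer converts the allylic and the homoallylic secondary alcohol into the enone and the beta,gamma-unsaturated ketone under near-neutral conditions that are standard for keeping a skipped double bond in place; the tertiary alcohol cannot be oxidised and the phenol is still masked against oxidation to a quinone.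

Step 19
Reactants: 32 (2E)-4-hydroxy-1-[(1R,2R)-2-{(4E)-6-[2-methoxy-3-methyl-5-(triisopropylsilyloxy)phenyl]-4-methyl-2-oxohex-4-en-1-yl}-1,2-dimethylcyclopentyl]-4-methylpent-2-en-1-one
Product: 33 (2E)-4-hydroxy-1-[(1R,2R)-2-{(4E)-6-(5-hydroxy-2-methoxy-3-methylphenyl)-4-methyl-2-oxohex-4-en-1-yl}-1,2-dimethylcyclopentyl]-4-methylpent-2-en-1-one
Conditions: Bu4NF/AcOH (1:1), THF, 0 °C
Reagents that add atoms: none
Why: Fluoride-mediated cleavage of the aryl silyl ether is fast at 0 °C, and buffering with acetic acid keeps the medium close to neutral so that neither fluoride nor phenoxide should move the skipped double bond into conjugation.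

**Compound list**

1 | butane-2,3-dione | CC(=O)C(C)=O | starting material
2 | dimethyl 3-oxopentanedioate | COC(=O)CC(=O)CC(=O)OC | starting material
3 | tetramethyl cis-1,5-dimethyl-3,7-dioxobicyclo[3.3.0]octane-2,4,6,8-tetracarboxylate (ester-bearing carbons enolisable, drawn without configuration) | O=C1C(C(=O)OC)[C@@]2(C)C(C(=O)OC)C(=O)C(C(=O)OC)[C@@]2(C)C1C(=O)OC | intermediate
4 | cis-1,5-dimethylbicyclo[3.3.0]octane-3,7-dione (meso) | O=C1C[C@@]2(C)CC(=O)C[C@@]2(C)C1 | intermediate
5 | mono-ketal of 4 with 2,2-dimethylpropane-1,3-diol: cis-1,5-dimethyl-7,7-(2,2-dimethylpropane-1,3-diyldioxy)bicyclo[3.3.0]octan-3-one | O=C1C[C@@]2(C)CC3(C[C@@]2(C)C1)OCC(C)(C)CO3 | intermediate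
6 | hydrazone of 5 (not isolated) | NN=C1C[C@@]2(C)CC3(C[C@@]2(C)C1)OCC(C)(C)CO3 | intermediate
7 | cis-1,5-dimethyl-3,3-(2,2-dimethylpropane-1,3-diyldioxy)bicyclo[3.3.0]octane (not isolated) | C1C[C@@]2(C)CC3(C[C@@]2(C)C1)OCC(C)(C)CO3 | intermediate
8 | cis-1,5-dimethylbicyclo[3.3.0]octan-3-one (meso) | O=C1C[C@@]2(C)CCC[C@@]2(C)C1 | intermediate
9 | lithium (1S,5R)-1,5-dimethylbicyclo[3.3.0]oct-2-en-3-olate (not isolated) | C1[C@@]2(C)CCC[C@@]2(C)C=C1O[Li] | intermediate
10 | (1S,5R)-1,5-dimethyl-3-(trimethylsilyloxy)bicyclo[3.3.0]oct-2-ene | C1[C@@]2(C)CCC[C@@]2(C)C=C1O[Si](C)(C)C | intermediate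
11 | trimethylsilyl 2-[(1R,2R)-2-formyl-1,2-dimethylcyclopentyl]acetate (not isolated) | C[Si](C)(C)OC(=O)C[C@@]1(C)CCC[C@@]1(C)C=O | intermediate
12 | 2-[(1R,2R)-2-formyl-1,2-dimethylcyclopentyl]acetic acid | OC(=O)C[C@@]1(C)CCC[C@@]1(C)C=O | intermediate
13 | 2-methylbut-3-yn-2-ol | CC(C)(O)C#C | starting material
14 | O,C-dilithium salt of 13 (not isolated) | [Li]OC(C)(C)C#C[Li] | intermediate
15 | 2-[(1R,2R)-2-(1,4-dihydroxy-4-methylpent-2-yn-1-yl)-1,2-dimethylcyclopentyl]acetic acid, both carbinol epimers (not isolated) | OC(=O)C[C@@]1(C)CCC[C@@]1(C)C(O)C#CC(C)(C)O | intermediate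
16 | (4aR,7aR)-1-(3-hydroxy-3-methylbut-1-yn-1-yl)-4a,7a-dimethylhexahydrocyclopenta[c]pyran-3(1H)-one, both C1 epimers | O=C1C[C@@]2(C)CCC[C@@]2(C)C(C#CC(C)(C)O)O1 | intermediate
17 | (4aR,7aR)-1-(3-hydroxy-3-methylbut-1-yn-1-yl)-4a,7a-dimethyloctahydrocyclopenta[c]pyran-3-ol, epimer mixture | OC1C[C@@]2(C)CCC[C@@]2(C)C(C#CC(C)(C)O)O1 | intermediate
18 | 3-bromoprop-1-yne | C#CCBr | starting material
19 | allenylzinc bromide (not isolated) | C=C=C[Zn]Br | intermediate
20 | 1-[(1R,2R)-2-(2-hydroxypent-4-yn-1-yl)-1,2-dimethylcyclopentyl]-4-methylpent-2-yne-1,4-diol, carbinol epimers | C#CCC(O)C[C@@]1(C)CCC[C@@]1(C)C(O)C#CC(C)(C)O | intermediate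
21 | (1R,2R)-1,2-dimethyl-1-[4-methyl-1,4-bis(triethylsilyloxy)pent-2-yn-1-yl]-2-[2-(triethylsilyloxy)pent-4-yn-1-yl]cyclopentane, carbinol epimers | C#CCC(O[Si](CC)(CC)CC)C[C@@]1(C)CCC[C@@]1(C)C(O[Si](CC)(CC)CC)C#CC(C)(C)O[Si](CC)(CC)CC | intermediate
22 | 4-methoxy-3-methylphenol | COc1ccc(O)cc1C | starting material
23 | (4-methoxy-3-methylphenoxy)triisopropylsilane | COc1ccc(O[Si](C(C)C)(C(C)C)C(C)C)cc1C | intermediate
24 | [2-methoxy-3-methyl-5-(triisopropylsilyloxy)phenyl]lithium (not isolated) | [Li]c1cc(O[Si](C(C)C)(C(C)C)C(C)C)cc(C)c1OC | intermediate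
25 | 2-methoxy-3-methyl-5-(triisopropylsilyloxy)benzaldehyde | COc1c(C)cc(O[Si](C(C)C)(C(C)C)C(C)C)cc1C=O | intermediate
26 | [2-methoxy-3-methyl-5-(triisopropylsilyloxy)phenyl]methanol | COc1c(C)cc(O[Si](C(C)C)(C(C)C)C(C)C)cc1CO | intermediate
27 | 2-methoxy-3-methyl-5-(triisopropylsilyloxy)benzyl bromide | COc1c(C)cc(O[Si](C(C)C)(C(C)C)C(C)C)cc1CBr | intermediate
28 | dimethyl[(1E)-2-methylalk-1-en-1-yl]alane formed from 21 by syn addition of CH3 and Al (not isolated) | C[Al](C)/C=C(\C)CC(O[Si](CC)(CC)CC)C[C@@]1(C)CCC[C@@]1(C)C(O[Si](CC)(CC)CC)C#CC(C)(C)O[Si](CC)(CC)CC | intermediate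
29 | (1R,2R)-1,2-dimethyl-1-[4-methyl-1,4-bis(triethylsilyloxy)pent-2-yn-1-yl]-2-{(4E)-6-[2-methoxy-3-methyl-5-(triisopropylsilyloxy)phenyl]-4-methyl-2-(triethylsilyloxy)hex-4-en-1-yl}cyclopentane, carbinol epimers | COc1c(C)cc(O[Si](C(C)C)(C(C)C)C(C)C)cc1C/C=C(\C)CC(O[Si](CC)(CC)CC)C[C@@]1(C)CCC[C@@]1(C)C(O[Si](CC)(CC)CC)C#CC(C)(C)O[Si](CC)(CC)CC | intermediate
30 | 1-[(1R,2R)-2-{(4E)-2-hydroxy-6-[2-methoxy-3-methyl-5-(triisopropylsilyloxy)phenyl]-4-methylhex-4-en-1-yl}-1,2-dimethylcyclopentyl]-4-methylpent-2-yne-1,4-diol, carbinol epimers | COc1c(C)cc(O[Si](C(C)C)(C(C)C)C(C)C)cc1C/C=C(\C)CC(O)C[C@@]1(C)CCC[C@@]1(C)C(O)C#CC(C)(C)O | intermediate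
31 | (2E)-1-[(1R,2R)-2-{(4E)-2-hydroxy-6-[2-methoxy-3-methyl-5-(triisopropylsilyloxy)phenyl]-4-methylhex-4-en-1-yl}-1,2-dimethylcyclopentyl]-4-methylpent-2-ene-1,4-diol, carbinol epimers | COc1c(C)cc(O[Si](C(C)C)(C(C)C)C(C)C)cc1C/C=C(\C)CC(O)C[C@@]1(C)CCC[C@@]1(C)C(O)/C=C/C(C)(C)O | intermediate
32 | (2E)-4-hydroxy-1-[(1R,2R)-2-{(4E)-6-[2-methoxy-3-methyl-5-(triisopropylsilyloxy)phenyl]-4-methyl-2-oxohex-4-en-1-yl}-1,2-dimethylcyclopentyl]-4-methylpent-2-en-1-one | COc1c(C)cc(O[Si](C(C)C)(C(C)C)C(C)C)cc1C/C=C(\C)CC(=O)C[C@@]1(C)CCC[C@@]1(C)C(=O)/C=C/C(C)(C)O | intermediate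
33 | (2E)-4-hydroxy-1-[(1R,2R)-2-{(4E)-6-(5-hydroxy-2-methoxy-3-methylphenyl)-4-methyl-2-oxohex-4-en-1-yl}-1,2-dimethylcyclopentyl]-4-methylpent-2-en-1-one (CNP0305066.1) | COc1c(C)cc(O)cc1C/C=C(\C)CC(=O)C[C@@]1(C)CCC[C@@]1(C)C(=O)/C=C/C(C)(C)O | target

**Step count and risks**

Total: 19 steps. Longest linear sequence: 15 steps (steps 1–10, then 15–19); the arene branch (steps 11–14) joins at step 15.

Steps most likely to fail:

1. Step 15. Transfer of a methyl group from aluminium in place of the alkenyl group, reductive dimerisation of the benzylic bromide at palladium, or slow transmetalation of the hindered alkenylalane could divert the coupling. Incomplete regiocontrol in the carbometalation would carry an inseparable isomer forward. The fallback replaces the direct alane coupling by a polarity-reversed, two-stage sequence. Starting again from 21, alane 28 is generated as in step 15 and quenched with iodine (THF, −30 °C) to give the isolable (E)-alkenyl iodide F1, which can be purified. Bromide 27 is converted with Zn and LiCl in THF into the benzylzinc bromide F2. Coupling of F1 with F2 under Pd(PPh3)4 catalysis (THF, rt) forms the same vinyl–benzyl bond with retention and returns to the route at 29.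

2. Step 5. Incomplete discrimination between the two enantiotopic methylene groups, or equilibration of the enolate before silylation, would leave the enol silane and everything after it short of enantiomeric purity. The fallback replaces asymmetric induction by separation of enantiomers. Ketone 8 is deprotonated with achiral i-Pr2NLi and silylated with Me3SiCl, which gives 10 together with its mirror image, the enol silane F3. Ozonolysis as in step 6 gives 12 together with its enantiomer, the acid F4. The acid mixture is combined with quinine and the diastereomeric salts are separated by fractional crystallisation. The quininium salt F5, which contains the (1R,2R)-acid, is partitioned between ether and 1 M HCl, which returns to the route at 12. The same crystallisation could also upgrade partly enriched 12 from step 6.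

3. Step 9. The lactol is held closed by the two quaternary ring carbons and may open too slowly to the hydroxy aldehyde, so that the organozinc is protonated in the aqueous medium before it adds; some allenyl carbinol may also form. The fallback generates the aldehyde in free form with the neighbouring hydroxyl capped. Lactone 16 is opened with MeNH(OMe)·HCl and Me3Al (CH2Cl2, 0 °C) to the hydroxy N-methoxy-N-methylamide F6, which is silylated at once (Et3SiOTf, 2,6-lutidine) to the bis(triethylsilyl) ether F7. Reduction with i-Bu2AlH (THF, −78 °C) gives the aldehyde F8, and Barbier propargylation with 18 and Zn (THF/aq. NH4Cl) gives the homopropargylic alcohol F9. A final silylation with Et3SiOTf returns to the route at 21, bypassing 17 and 20.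

**Further compounds**

F1 | step 15 | (1R,2R)-2-[(4E)-5-iodo-4-methyl-2-(triethylsilyloxy)pent-4-en-1-yl]-1,2-dimethyl-1-[4-methyl-1,4-bis(triethylsilyloxy)pent-2-yn-1-yl]cyclopentane | I/C=C(\C)CC(O[Si](CC)(CC)CC)C[C@@]1(C)CCC[C@@]1(C)C(O[Si](CC)(CC)CC)C#CC(C)(C)O[Si](CC)(CC)CC
F2 | step 15 | [2-methoxy-3-methyl-5-(triisopropylsilyloxy)benzyl]zinc bromide | COc1c(C)cc(O[Si](C(C)C)(C(C)C)C(C)C)cc1C[Zn]Br
F3 | step 5 | (1R,5S)-1,5-dimethyl-3-(trimethylsilyloxy)bicyclo[3.3.0]oct-2-ene (mirror image of 10) | C1[C@]2(C)CCC[C@]2(C)C=C1O[Si](C)(C)C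
F4 | step 5 | 2-[(1S,2S)-2-formyl-1,2-dimethylcyclopentyl]acetic acid (enantiomer of 12) | OC(=O)C[C@]1(C)CCC[C@]1(C)C=O
F5 | step 5 | quininium 2-[(1R,2R)-2-formyl-1,2-dimethylcyclopentyl]acetate | COC1=CC2=C(C=CN=C2C=C1)[C@H]([C@@H]3C[C@@H]4CC[NH+]3C[C@@H]4C=C)O.[O-]C(=O)C[C@@]1(C)CCC[C@@]1(C)C=O
F6 | step 9 | 2-[(1R,2R)-2-(1,4-dihydroxy-4-methylpent-2-yn-1-yl)-1,2-dimethylcyclopentyl]-N-methoxy-N-methylacetamide | CON(C)C(=O)C[C@@]1(C)CCC[C@@]1(C)C(O)C#CC(C)(C)O
F7 | step 9 | 2-{(1R,2R)-1,2-dimethyl-2-[4-methyl-1,4-bis(triethylsilyloxy)pent-2-yn-1-yl]cyclopentyl}-N-methoxy-N-methylacetamide | CON(C)C(=O)C[C@@]1(C)CCC[C@@]1(C)C(O[Si](CC)(CC)CC)C#CC(C)(C)O[Si](CC)(CC)CC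
F8 | step 9 | 2-{(1R,2R)-1,2-dimethyl-2-[4-methyl-1,4-bis(triethylsilyloxy)pent-2-yn-1-yl]cyclopentyl}acetaldehyde | O=CC[C@@]1(C)CCC[C@@]1(C)C(O[Si](CC)(CC)CC)C#CC(C)(C)O[Si](CC)(CC)CC
F9 | step 9 | 1-{(1R,2R)-1,2-dimethyl-2-[4-methyl-1,4-bis(triethylsilyloxy)pent-2-yn-1-yl]cyclopentyl}pent-4-yn-2-ol | C#CCC(O)C[C@@]1(C)CCC[C@@]1(C)C(O[Si](CC)(CC)CC)C#CC(C)(C)O[Si](CC)(CC)CC
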